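## Retrosynthetic overview

1. Numbering (daucane): the five-membered ring is C1 (quaternary CMe), C2-C3 (CH2CH2), C4 (C(OH)iPr) and C5 (fusion CH). The seven-membered ring is C1, C5, C6 (CHO-acyl), C7=C8 (C8 carries methyl C14), C9 (CHOH) and C10 (CH2).
2. Endgame: the target comes from ene-dione 15 (C6=O, C7=C8, C9=O) by C4-OH-directed reduction at C6, anisoylation, then 1,2-reduction at C9 anti to the C1 methyl group.
3. Key disconnection: C10-C1 (together with C7-C8). It is a formal [4+3] union of silylene-bridged siloxydiene 6 and siloxyvinyldiazoacetate 9: cyclopropanation of C6=C7, then divinylcyclopropane rearrangement.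
4. Enabling feature: in the seven-membered ring the oxygenated carbons C6 and C9 flank C7=C8. At the bis-enol level the ring is therefore a cyclohepta-1,4-diene (C5=C6-C7-C8=C9) whose only sp3-sp3 bond is C10-C1, the Cope retron. The C4 hydroxyl on the five-membered ring sits 1,3 to the C6 oxygen, so one silicon atom can bridge both and relay C4 to C1.
5. Ring order: five-membered ring (ring contraction of (S)-terpinen-4-ol), temporary six-membered dioxasilin ring, transient cyclopropane, seven-membered ring last. C4 is bought; C1, C5, C6 and C9 are relayed from it.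

Key step: step 8

Assumption: (S)-(+)-terpinen-4-ol is bought as an enantiopure lot; it is the only source of chirality in the route.

## Route

Step 1
Reactants: 1 (S)-(+)-terpinen-4-ol
Product: 2 (3S)-3-hydroxy-6-oxo-3-(propan-2-yl)heptanal
Conditions: O3, CH2Cl2/MeOH, -78 °C; then Me2S, -78 to 23 °C
Reagents that add atoms: ozone, [O-][O+]=O
Why: Ozonolysis (Criegee mechanism) with reductive work-up should cleave the only C=C bond and leave the bought carbinol centre C4 untouched.

Step 2
Reactants: 2 (3S)-3-hydroxy-6-oxo-3-(propan-2-yl)heptanal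
Product: 3 (5R)-5-hydroxy-2-methyl-5-(propan-2-yl)cyclopent-1-ene-1-carbaldehyde
Conditions: dibenzylammonium trifluoroacetate (0.3 equiv), toluene, 50 °C
Reagents that add atoms: none
Why: Intramolecular aldol condensation through the aldehyde enamine (5-enolexo-exo-trig attack on the methyl ketone) should outrun loss of the tertiary hydroxyl and give the five-membered ring with C5=C1 in place.

Step 3
Reactants: 3 (5R)-5-hydroxy-2-methyl-5-(propan-2-yl)cyclopent-1-ene-1-carbaldehyde
Product: 4 (1R)-2-(1-hydroxyethyl)-3-methyl-1-(propan-2-yl)cyclopent-2-en-1-ol (both epimers at the new carbinol carbon)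
Conditions: MeMgBr (2.3 equiv), THF, -78 to 0 °C; aq NH4Cl
Reagents that add atoms: methylmagnesium bromide, C[Mg]Br
Why: 1,2-Grignard addition to the enal (the first equivalent deprotonates the hydroxyl) brings in C7; the new carbinol centre is erased in the next step.

Step 4
Reactants: 4 (1R)-2-(1-hydroxyethyl)-3-methyl-1-(propan-2-yl)cyclopent-2-en-1-ol
Product: 5 1-[(5R)-5-hydroxy-2-methyl-5-(propan-2-yl)cyclopent-1-en-1-yl]ethan-1-one
Conditions: MnO2 (20 equiv), CH2Cl2, 23 °C
Reagents that add atoms: none
Why: MnO2 oxidation is selective for the secondary allylic alcohol, and the tertiary alcohol cannot be oxidised.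

Step 5
Reactants: 5 1-[(5R)-5-hydroxy-2-methyl-5-(propan-2-yl)cyclopent-1-en-1-yl]ethan-1-one
Product: 6 (7aR)-5-methyl-4-methylidene-2,2,7a-tri(propan-2-yl)-4,6,7,7a-tetrahydrocyclopenta[d][1,3,2]dioxasiline (silylene-bridged 2-siloxydiene)
Conditions: iPr2Si(OTf)2 (1.1 equiv), Et3N (4 equiv), CH2Cl2, -20 to 23 °C
Reagents that add atoms: diisopropylsilyl bis(trifluoromethanesulfonate), CC(C)[Si](OS(=O)(=O)C(F)(F)F)(OS(=O)(=O)C(F)(F)F)C(C)C
Why: Soft enolisation with a silyl triflate and an amine (silyl enol ether formation) can only remove a C7 proton next to the ketone, and the bifunctional silicon reagent ties the enol oxygen to the C4 oxygen in a six-membered ring.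

Step 6
Reactants: 7 methyl acetoacetate
Product: 8 methyl 2-diazo-3-oxobutanoate
Conditions: 4-acetamidobenzenesulfonyl azide, Et3N, MeCN, 0 to 23 °C
Reagents that add atoms: 4-acetamidobenzenesulfonyl azide, CC(=O)Nc1ccc(cc1)S(=O)(=O)N=[N+]=[N-]
Why: Regitz diazo transfer to the activated methylene group is a standard reaction of 1,3-dicarbonyl compounds.

Step 7
Reactants: 8 methyl 2-diazo-3-oxobutanoate
Product: 9 methyl 3-[(tert-butyldimethylsilyl)oxy]-2-diazobut-3-enoate
Conditions: TBSOTf, Et3N, CH2Cl2, 0 °C
Reagents that add atoms: tert-butyldimethylsilyl trifluoromethanesulfonate, CC(C)(C)[Si](C)(C)OS(=O)(=O)C(F)(F)F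
Why: Silyl enol ether formation at the acetyl group turns the diazo ketoester into the vinyldiazoacetate that carries C8, C9, C10 and C14.

Step 8
Reactants: 6 silylene-bridged 2-siloxydiene; 9 methyl 3-[(tert-butyldimethylsilyl)oxy]-2-diazobut-3-enoate
Product: 11 silylene-bridged tricyclic cyclohepta-1,4-diene ester (1R,4R), via spiro divinylcyclopropane 10 (not isolated)
Conditions: Rh2(O2CC7H15)4 (dirhodium tetraoctanoate, 1 mol %), hexanes, 23 °C, slow addition of 9 (1.5 equiv); then toluene, 80 °C
Reagents that add atoms: none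
Why: The dirhodium carbenoid from 9 (loss of N2) transfers its carbene carbon C8 in a concerted, asynchronous [2+1] addition to the electron-rich terminal C6=C7 enol ether bond of 6 and closes spiro cyclopropane 10 with the siloxyvinyl group cis to the cyclopentenyl group (ester away from the larger alkene substituent), the normal outcome for donor/acceptor vinylcarbenoids. On warming, 10 undergoes the divinylcyclopropane-cycloheptadiene (Cope) rearrangement, a [3,3]-sigmatropic shift through the endo boat transition state in which the strained, donor/acceptor-weakened C6-C8 bond breaks while C10-C1 forms and closes the seven-membered ring; the whole is the known tandem cyclopropanation/Cope formal [4+3] cycloaddition of vinyldiazoacetates with 2-siloxydienes, which also builds methyl-bearing quaternary carbons from 1-alkenyl-2-methylcycloalkenes. The only new stereocentre, C1, is controlled by C4 through the temporary dioxasilin ring: the enol oxygen on C6 is held on the face of the C4 oxygen, so C7 is tilted toward the isopropyl face, the face of C6=C7 that looks at the C1 methyl group is closed by allylic strain, and the carbenoid adds to the other face. C8 then stands above the isopropyl face with C7 next to the methyl group, which is already the reactive boat conformer, so C10 can reach C1 only from that face and the methyl group ends cis to the C4 oxygen as in the target, whereas a cyclopropane formed on the other face cannot align its C6-C8 bond with the C5=C1 pi bond while the silicon bridge is intact. The step needs attack at the carbenoid carbon rather than at its vinylogous end (C10), and reaction at C6=C7 rather than at C5=C1; a carboxylate catalyst in a hydrocarbon solvent and the hindered, tetrasubstituted nature of C5=C1 should secure both. One operation thus joins two small fragments, makes the ring and the quaternary centre, and places C6 and C9 at the ketone level and C14 on C8.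

Step 9
Reactants: 11 silylene-bridged tricyclic cyclohepta-1,4-diene ester
Product: 13 C14 allylic acetate of the tricycle (1R,4R), via aluminium alkoxide 12 (not isolated)
Conditions: DIBAL-H (2.4 equiv), CH2Cl2, -78 °C; then pyridine, DMAP, Ac2O, -78 to 0 °C
Reagents that add atoms: acetic anhydride, CC(=O)OC(C)=O
Why: DIBAL-H reduction of the conjugated ester to the primary allylic alkoxide, followed by acetylation in the same flask, leaves both silyl enol ethers intact and puts a leaving group on C14 only.

Step 10
Reactants: 13 C14 allylic acetate of the tricycle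
Product: 15 (1R,4R,5R)-4-hydroxydauc-7-ene-6,9-dione, via exo-methylene diketone 14 (not isolated)
Conditions: Et3N·3HF, THF, 0 to 23 °C; then DBU (0.2 equiv), CH2Cl2, 0 °C
Reagents that add atoms: none
Why: Fluoride desilylation frees both ketones and the C4 hydroxyl, the C9 enolate expels the C14 acetate (E1cB) to give 14, and base-mediated alkene isomerisation through the doubly activated C7 position brings C7=C8 into conjugation while C5 equilibrates to the trans-fused epimer (C6 anti to isopropyl, hydrogen bond from O4 to the C6 carbonyl).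

Step 11
Reactants: 15 (1R,4R,5R)-4-hydroxydauc-7-ene-6,9-dione
Product: 16 (1R,4R,5S,6S)-4,6-dihydroxydauc-7-en-9-one
Conditions: Me4NBH(OAc)3 (5 equiv), MeCN/AcOH, -30 °C
Reagents that add atoms: none
Why: In the Evans-Saksena reduction the C4 hydroxyl should bind boron and deliver hydride to C6 from the methyl-bearing face, so that O6 ends anti to the C1 methyl group, while the C9 ketone has no hydroxyl within reach and is inert to this mild hydride.

Step 12
Reactants: 16 (1R,4R,5S,6S)-4,6-dihydroxydauc-7-en-9-one; 17 4-methoxybenzoyl chloride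
Product: 18 (1R,4R,5S,6S)-4-hydroxy-9-oxodauc-7-en-6-yl 4-methoxybenzoate
Conditions: Et3N, DMAP, CH2Cl2, 23 °C
Reagents that add atoms: none
Why: DMAP-catalysed acylation should take the only secondary hydroxyl, since the hindered tertiary C4 hydroxyl does not compete.

Step 13
Reactants: 18 (1R,4R,5S,6S)-4-hydroxy-9-oxodauc-7-en-6-yl 4-methoxybenzoate
Product: 19 target, (1R,4R,5S,6S,9R)-4,9-dihydroxydauc-7-en-6-yl 4-methoxybenzoate
Conditions: NaBH4, CeCl3·7H2O, MeOH, -78 °C
Reagents that add atoms: none
Why: Luche 1,2-reduction spares the aryl ester, and hydride should reach C9 from the face opposite to the axial, 1,3-related C1 methyl group, which puts the C9 hydroxyl cis to that methyl group.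

## Compound list

1 | (S)-(+)-terpinen-4-ol, (1S)-4-methyl-1-(propan-2-yl)cyclohex-3-en-1-ol | CC1=CC[C@](O)(C(C)C)CC1 | starting material
2 | (3S)-3-hydroxy-6-oxo-3-(propan-2-yl)heptanal | O=CC[C@](O)(C(C)C)CCC(C)=O | intermediate
3 | (5R)-5-hydroxy-2-methyl-5-(propan-2-yl)cyclopent-1-ene-1-carbaldehyde | O=CC1=C(C)CC[C@@]1(O)C(C)C | intermediate
4 | (1R)-2-(1-hydroxyethyl)-3-methyl-1-(propan-2-yl)cyclopent-2-en-1-ol, both carbinol epimers | CC(O)C1=C(C)CC[C@@]1(O)C(C)C | intermediate
5 | 1-[(5R)-5-hydroxy-2-methyl-5-(propan-2-yl)cyclopent-1-en-1-yl]ethan-1-one | CC(=O)C1=C(C)CC[C@@]1(O)C(C)C | intermediate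
6 | (7aR)-5-methyl-4-methylidene-2,2,7a-tri(propan-2-yl)-4,6,7,7a-tetrahydrocyclopenta[d][1,3,2]dioxasiline | C=C1O[Si](C(C)C)(C(C)C)O[C@@]2(C(C)C)CCC(C)=C12 | intermediate
7 | methyl acetoacetate | COC(=O)CC(C)=O | starting material
8 | methyl 2-diazo-3-oxobutanoate | COC(=O)C(=[N+]=[N-])C(C)=O | intermediate
9 | methyl 3-[(tert-butyldimethylsilyl)oxy]-2-diazobut-3-enoate | COC(=O)C(=[N+]=[N-])C(=C)O[Si](C)(C)C(C)(C)C | intermediate
10 | spiro cyclopropane on C6 of the dioxasilin ring; C8 carries CO2Me and the 1-siloxyvinyl group, the latter cis to the cyclopentenyl group; C8 on the isopropyl face | COC(=O)[C@]1(C(=C)O[Si](C)(C)C(C)(C)C)C[C@]12O[Si](C(C)C)(C(C)C)O[C@@]3(C(C)C)CCC(C)=C23 | intermediate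
11 | (1R,4R)-tricycle: daucane skeleton with C5=C6 and C8=C9, O4 and O6 bridged by Si(iPr)2, OTBS on C9, CO2Me (C14) on C8 | COC(=O)C1=C(O[Si](C)(C)C(C)(C)C)C[C@@]2(C)CC[C@]3(C(C)C)O[Si](C(C)C)(C(C)C)OC(C1)=C23 | intermediate
12 | diisobutylaluminium alkoxide of the C14 alcohol derived from 11 | CC(C)C[Al](CC(C)C)OCC1=C(O[Si](C)(C)C(C)(C)C)C[C@@]2(C)CC[C@]3(C(C)C)O[Si](C(C)C)(C(C)C)OC(C1)=C23 | intermediate
13 | (1R,4R)-tricycle as 11 with CH2OAc (C14) on C8 | CC(=O)OCC1=C(O[Si](C)(C)C(C)(C)C)C[C@@]2(C)CC[C@]3(C(C)C)O[Si](C(C)C)(C(C)C)OC(C1)=C23 | intermediate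
14 | (1R,4R,5R)-4-hydroxydauc-8(14)-ene-6,9-dione | O=C1CC(=C)C(=O)C[C@@]2(C)CC[C@@](O)(C(C)C)[C@H]12 | intermediate
15 | (1R,4R,5R)-4-hydroxydauc-7-ene-6,9-dione, trans-fused | O=C1C=C(C)C(=O)C[C@@]2(C)CC[C@@](O)(C(C)C)[C@H]12 | intermediate
16 | (1R,4R,5S,6S)-4,6-dihydroxydauc-7-en-9-one | O[C@H]1C=C(C)C(=O)C[C@@]2(C)CC[C@@](O)(C(C)C)[C@H]12 | intermediate
17 | 4-methoxybenzoyl chloride | COc1ccc(cc1)C(Cl)=O | starting material
18 | (1R,4R,5S,6S)-4-hydroxy-9-oxodauc-7-en-6-yl 4-methoxybenzoate | COc1ccc(C(=O)O[C@H]2C=C(C)C(=O)C[C@@]3(C)CC[C@@](O)(C(C)C)[C@H]23)cc1 | intermediate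
19 | (3R,3aS,4S,7R,8aR)-3,7-dihydroxy-6,8a-dimethyl-3-(propan-2-yl)-1,2,3,3a,4,7,8,8a-octahydroazulen-4-yl 4-methoxybenzoate | COc1ccc(C(=O)O[C@H]2C=C(C)[C@H](O)C[C@@]3(C)CC[C@@](O)(C(C)C)[C@H]23)cc1 | target

## Step count and risks

Total step count: 13.
Longest linear sequence: 11 (steps 1-5 and 8-13).

**Step 8.**
- What may go wrong: the enol ether carbon C7 may attack the vinylogous end of the carbenoid, the carbenoid may add to the wrong face of the bridged diene, or the cyclopropane may stall before the rearrangement.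
- Fallback: stereocontrol is moved from the temporary ring to the catalyst. Setting out from 5, TESOTf and Et3N give the open bis(triethylsilyl) diene F1.
- F1 reacts with 9 under dirhodium tetrakis[(S)-(1-adamantyl)(phthalimido)acetate], Rh2(S-PTAD)4 (its mirror image if the sense of induction requires it). This gives the bicyclic cycloheptadiene ester F2 under reagent control.
- DIBAL-H followed by Ac2O gives the bicyclic allylic acetate F3. Et3N·3HF followed by DBU brings the material back to the route at 15.

**Step 11.**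
- What may go wrong: ligand exchange at the hindered tertiary hydroxyl may be slow, or hydride may arrive from the face opposite to the methyl group.
- Fallback: the intrinsic facial bias is accepted and corrected by inversion. Setting out from 15, NaBH4/CeCl3 should reduce both ketones anti to the C1 methyl group and give the 6-epi triol F4, with C9 already correct.
- TESCl and imidazole should silylate the less hindered C9 hydroxyl to give the 9-O-triethylsilyl ether F5.
- Mitsunobu esterification with 4-methoxybenzoic acid, PPh3 and DIAD inverts C6 and gives the silylated anisate F6. HF·pyridine then returns to the route at 19.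

**Step 10.**
- What may go wrong: the tertiary hydroxyl may be lost by beta-elimination, or the exocyclic enone may oligomerise before it isomerises.
- Fallback: the exocyclic enone is avoided altogether. Setting out from 13, hydrogenolysis of the allylic acetate with Pd(PPh3)4 and LiBHEt3 gives the C8-methyl bis-enol ether F7.
- Et3N·3HF gives the saturated 1,4-diketone F8. IBX dehydrogenation in DMSO between the two carbonyl groups returns to the route at 15.

## Further compounds

F1 | step 8 | (R)-triethyl{[2-methyl-5-(propan-2-yl)-5-(triethylsilyloxy)cyclopent-1-en-1-yl]ethenyloxy}silane, open bis(triethylsilyl) diene | C=C(O[Si](CC)(CC)CC)C1=C(C)CC[C@@]1(O[Si](CC)(CC)CC)C(C)C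
F2 | step 8 | (1R,4R)-bicyclic cycloheptadiene ester, OTES on C4 and C6, OTBS on C9, CO2Me on C8 | COC(=O)C1=C(O[Si](C)(C)C(C)(C)C)C[C@@]2(C)CC[C@@](O[Si](CC)(CC)CC)(C(C)C)C2=C(O[Si](CC)(CC)CC)C1
F3 | step 8 | (1R,4R)-bicyclic allylic acetate, as F2 with CH2OAc on C8 | CC(=O)OCC1=C(O[Si](C)(C)C(C)(C)C)C[C@@]2(C)CC[C@@](O[Si](CC)(CC)CC)(C(C)C)C2=C(O[Si](CC)(CC)CC)C1
F4 | step 11 | (1R,4R,5S,6R,9R)-dauc-7-ene-4,6,9-triol (6-epi triol) | O[C@@H]1C=C(C)[C@H](O)C[C@@]2(C)CC[C@@](O)(C(C)C)[C@H]12
F5 | step 11 | 9-O-triethylsilyl ether of F4 | O[C@@H]1C=C(C)[C@H](O[Si](CC)(CC)CC)C[C@@]2(C)CC[C@@](O)(C(C)C)[C@H]12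
F6 | step 11 | 9-O-triethylsilyl ether of 19 | COc1ccc(C(=O)O[C@H]2C=C(C)[C@H](O[Si](CC)(CC)CC)C[C@@]3(C)CC[C@@](O)(C(C)C)[C@H]23)cc1
F7 | step 10 | (1R,4R)-tricycle as 11 with CH3 (C14) on C8 | CC1=C(O[Si](C)(C)C(C)(C)C)C[C@@]2(C)CC[C@]3(C(C)C)O[Si](C(C)C)(C(C)C)OC(C1)=C23
F8 | step 10 | (1R,4R,5R)-4-hydroxydaucane-6,9-dione, both C8 epimers | O=C1CC(C)C(=O)C[C@@]2(C)CC[C@@](O)(C(C)C)[C@H]12
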